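**Retrosynthetic overview**
- The plan rests on acyl C1, the ester C=O. It is the only functionalised carbon of the C22 chain and lies between C2, the end of a straight unsubstituted C21 alkyl group, and the primary oxygen of the ArCH2CH2CH2O unit, so it can be taken out as CO.
- Cutting C1–C2 and C1–O together gives 1-henicosene, carbon monoxide and 3-(4-hydroxyphenyl)propan-1-ol. These are rejoined in one palladium-hydride hydroalkoxycarbonylation with the phenol left free.
- 1-Henicosene is cut at C3–C4 into 1-bromooctadecane and allylmagnesium bromide (copper-catalysed Grignard coupling).
- No ring is formed. The only ring, the 1,4-disubstituted benzene, arrives with the purchased alcohol, and there is no stereocentre to set.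

Key step: step 2

Remark: the target has no stereocentre and no stereogenic double bond, so the compound as drawn is the single species asked for; copper- and palladium-bound species of the catalytic cycles exist only in catalytic amount and carry no compound number.

**Step 1**
Reactants: 1 1-bromooctadecane; 2 allylmagnesium bromide
Product: 3 1-henicosene
Conditions: 2 (1.5 equiv, 1 M in Et2O), Li2CuCl4 (3 mol%), THF, 0 °C to rt; aq NH4Cl; SiO2 plug (hexane), recrystallisation from acetone at −20 °C
Reagents that add atoms: allylmagnesium bromide (2), C=CC[Mg]Br
Why: Copper-catalysed sp3–sp3 Grignard cross-coupling (Kochi type), in which a catalytic allylcuprate displaces the unhindered primary bromide, the two equivalent allyl termini allow only one alkene, the terminal double bond is untouched and no stereocentre is formed.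

**Step 2**
Reactants: 3 1-henicosene; 4 carbon monoxide; 5 3-(4-hydroxyphenyl)propan-1-ol
Product: 6 3-(4-hydroxyphenyl)propyl docosanoate
Conditions: Pd(OAc)2 (1 mol%), 1,2-(tBu2PCH2)2C6H4 (4 mol%), MeSO3H (10 mol%), CO (30 bar), 5 (1.3 equiv), degassed PhMe (ca. 1 M), 95 °C, autoclave; aq NaHCO3 wash, SiO2, recrystallisation from EtOH
Reagents that add atoms: carbon monoxide (4), [C-]#[O+]; 3-(4-hydroxyphenyl)propan-1-ol (5), OCCCc1ccc(O)cc1
Why: Pd(OAc)2, the diphosphine and MeSO3H form the cationic hydride [(P–P)PdH]+, which adds to C1=C2 of 3 with palladium on the terminal carbon; CO inserts into that Pd–CH2 bond (new bond acyl C1–C2) and the primary hydroxyl of 5 cleaves the resulting docosanoyl palladium species (new bond C1–O), releasing 6 and returning the hydride, so every atom of the three components ends up in the product. The closest known reaction type is the linear-selective, isomerising palladium-catalysed hydroalkoxycarbonylation (hydroesterification) of long-chain alkenes and unsaturated fatty esters with this ligand and acid, which has also been run with higher primary alcohols in inert co-solvents. No ring is closed and no stereocentre is created. Linear over branched selectivity is needed and comes from the four tert-butyl groups of the chelate: secondary palladium alkyls revert by β-hydride elimination and chain walking, and their crowded acyls are alcoholysed far more slowly than the terminal one, so any internal henicosene formed on the way is still drawn into the unbranched acyl. Aliphatic over phenolic O-acylation is also needed and rests on the greater nucleophilicity of the CH2OH group in a medium too acidic for phenoxide to exist; keeping 5 in excess over 3 reinforces it, because free primary hydroxyl then remains until the alkene is consumed, and an aryl ester formed by accident is an activated ester that the acid should pass on to the primary alcohol. The high concentration makes up for the absence of alcohol as solvent in the rate-limiting alcoholysis, and the acid is largely buffered by the excess phosphine, which should keep Friedel–Crafts alkylation of the phenol ring by 3 negligible.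

**Compound list**
1 | 1-bromooctadecane | CCCCCCCCCCCCCCCCCCBr | starting material
2 | allylmagnesium bromide | C=CC[Mg]Br | starting material
3 | 1-henicosene (henicos-1-ene) | CCCCCCCCCCCCCCCCCCCC=C | intermediate
4 | carbon monoxide | [C-]#[O+] | starting material
5 | 3-(4-hydroxyphenyl)propan-1-ol | OCCCc1ccc(O)cc1 | starting material
6 | 3-(4-hydroxyphenyl)propyl docosanoate (achiral) | CCCCCCCCCCCCCCCCCCCCCC(=O)OCCCc1ccc(O)cc1 | target

Total step count: 2
Longest linear sequence: 2 (1 → 3 → 6)

**Steps most likely to fail** (the route has only two steps, so both are ranked and there is no third)

1. **Step 2.**
   - Risk: alcoholysis of the acyl palladium by a near-stoichiometric alcohol may be slow. The catalyst could then decay to palladium black while the alkene drifts to internal isomers. O-chemoselectivity may erode late in the run through acylation of the phenol, and acid-promoted C-alkylation of the electron-rich ring by the alkene may compete.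
   - Fallback, from 3 back to 6: the C–C and the C–O(arylpropyl) bond formations are separated. Compound 3 is carbonylated with 4 by the same palladium hydride catalyst in methanol/toluene. This is the setting in which the reaction is best established, because solvent methanol cleaves the acyl quickly. It gives methyl docosanoate F1, which can be freed from branched isomers by recrystallisation.
   - F1 is then transesterified with 5 by immobilised Candida antarctica lipase B in toluene at 60 °C, with methanol removed under reduced pressure. The lipase acylates primary aliphatic hydroxyl groups and leaves phenols alone, so 6 should be reached without a protecting group.

2. **Step 1.**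
   - Risk: displacement of the bromide may be incomplete. Halogen–magnesium exchange or β-hydride elimination at copper may degrade the C18 chain to hydrocarbons. Unsaturated material of that kind would be carbonylated in step 2 to a homologous ester that is hard to remove.
   - Fallback, from 1 back to 3: the polarity of the coupling is reversed. Compound 1 is converted with magnesium turnings in THF into octadecylmagnesium bromide F2. This is allylated with allyl bromide (C=CCBr; CuI cat., THF, 0 °C), a displacement on a highly reactive allylic halide.
   - The side processes of this variant (protonation or Wurtz coupling of the chain) give only saturated material. That material is inert in step 2 and is easily separated from the polar product 6.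

**Further compounds**
F1 | step 2 | methyl docosanoate | CCCCCCCCCCCCCCCCCCCCCC(=O)OC
F2 | step 1 | octadecylmagnesium bromide | CCCCCCCCCCCCCCCCCC[Mg]Br
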